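The numbers stand for no real mixture; the result is computed.

The closed, stirred flask held starting material and partner, the partner charged in excess, and three steps drew on the starting material.

starting material 0.11 M; partner 0.165 M; time 50 s

    starting material + partner → target (k1 = 0.160 /M/s)
    crystals ⇌ target, rate k2*(cs2 - [target]) while solid is left; crystals form when [target] > cs2 (cs2 = 1.4 mM, k2 = 8.53 /s)
    starting material → side product A (k3 = 0.0165 /s)
    2 starting material → side product B (k4 = 0.305 /M/s)

- percent here means starting material units held: one side product B counts as two
- what is said of target includes crystals
- a doubled species enters its step squared and goes two at a time
- crystals is a solid; its amount is given per volume of the solution
- the reaction counts as stopped when no species that holds the starting material changes by six tenths of a point or more over the second half of the time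
- run time (flask): 50 s

1. why nothing more happens at 50 s, or that something still does (forward and back rates have come level / all of the starting material has reacted / it is still moving / the partner has run out first)
2. share of the starting material used up at 50 s
3. target at 50 s, in percent of the starting material charged
4. side product B at 50 s, in percent of the starting material charged

I froze c(partner). A first pass with partner at its charge gave an estimate of 37.5 mM of target, so I held c(partner) at its charge minus half of that. The partner step then counted as pseudo-first-order.

c(partner) = 0.146 M
kf = partner-step constant × c(partner) + side-product-A constant = 0.0399 /s
c× = kf / (twice the side-product-B constant) = 65.4 mM

I called c× the crossover concentration, the level of starting material at which the doubled step and the two first-order steps use it up equally.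

With c(partner) frozen, c(starting material) at its charge stood above c×, so in my reckoning the doubled step led in the first instants, at ρ = 1.68 times the first-order pair. By my reckoning, c(starting material) reached c× at 5.68 s, and from there the first-order pair led. Target passing 1.4 mM went on to crystals, which count as target, and no rate of starting material contains target, so I dropped that step. Towards the end, the integrated rate law gave:

left = e^(−kf·t) / [1 + ρ(1 − e^(−kf·t))] = 5.55%, so conversion = 94.5%
time integral of c(starting material) = 1.47 M·s
target = 31.3%; side product A = 22.1%; side product B, by balance = 41.1%

At half the time my reckoning left 17.9%, which was 12 percentage points above its value at the end, so I answered that the flask was still moving.

The forecast said that it is still moving, with 94.2% used up, target at 31.5% and side product B at 40.6%, noting that “crystals count as target, so step 2 does not affect the totals”.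

The flask showed that it is still moving, with 94.2% used up, target at 31.4% and side product B at 40.7%. Its partner stood at 79% of charge at 50.0 s, and the level halfway between that and the charge was 89.5%, against my frozen 88.6%. In the neighbour charged with 0.66 M of partner, taken at that charge, c× came to 200 mM, above its charge of starting material. At its conversion of 99.8%, I took the run as complete, which put side product B at 20.3%. That neighbour held 20.8% at 50.0 s.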